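## The problem

Target 14, 6-heneicosyl-2,4-dimethoxyphenol, is one benzene ring with a free hydroxyl at C1, methoxy groups at C2 and C4, and an unbranched saturated C21 chain at C6 (chain carbons C1' to C21', counted from the ring). No rings have to be joined and there is no stereocentre, so nothing needs stereocontrol. The open questions are where the ring oxygens come from, how the C1 oxygen is kept distinct from the two methyl ethers, and how a chain without any functional group is attached. The C1 hydroxyl is para to the C4 methoxy group, so the ring is a hydroquinone monoether that air, chemical oxidants or an anode turn into a quinone; strong protic or Lewis acids would also attack the methyl ethers. The chain has no handle, so a bond made inside it must leave no residue, and its waxy nature argues for attaching it late, in one convergent step, from an even-numbered fatty acid. The enabling feature is bond C2'–C3': both carbons are primary sp3 carbons, and each is what is left of a carboxylic acid after decarboxylation, C2' from a 3-arylpropanoic acid and C3' from the C20 saturated fatty acid (2 + 19 = 21 chain carbons). Two carbons of the same polarity can only be joined through radicals, and the radicals must be made reductively so that the electron-rich ring is spared. The C1 hydroxyl is ortho to the chain and would close a six-membered lactone onto any activated propanoate, so it must be masked until the chain is complete, by a group that survives base, hydrogenation and cathodic reduction and leaves in dilute acid.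

## Retrosynthesis

14 ⇒ 13. Only the O–CH2 bond of a methoxymethyl ether on the C1 oxygen is cut, so 13 already has the whole skeleton. This acetal is preferred to a benzyl ether, which would be lost in the hydrogenation, and to a third methyl ether, which could not be removed selectively. The forward step needs dilute acid that leaves the aryl methyl ethers alone, and exclusion of air.

13 ⇒ 10 + 12. The chain is cut at C2'–C3'. Cutting the ring–C1' bond would need a C21 alkyl metal and an aryl halide crowded by an ortho alkoxy group. Cutting C1'–C2' (olefination of aldehyde 4 with a C20 ylide) is classical but needs a later hydrogenation; it is kept as the fallback. Cuts deeper in the chain make both fragments bespoke. The C2'–C3' cut gives two redox-active esters, 10 from a small arylpropanoic acid and 12 from a commodity fatty acid, and both activating groups leave without trace. The forward reaction must join two primary carbons of like polarity under reducing conditions, tolerate the acetal and the ring, and favour the cross product over the two homodimers.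

10 ⇒ 8 + 9 and 12 ⇒ 11 + 9. Each ester C(O)–O bond is cut to the free acid (8 or 11) and N-hydroxyphthalimide 9. Acid 11 is bought; 8 is a compact acid with the final oxygen pattern. The forward step is a carbodiimide esterification, and with the C1 oxygen masked in 8 no lactone can form.

8 ⇒ 7 ⇒ 4 + 5. Acid 8 comes from cinnamic acid 7 by hydrogenation. The C1'=C2' double bond of 7 is cut to aldehyde 4 and malonic acid 5. Malonic acid supplies C2' and two carboxyl carbons: one is lost in the condensation, the other in the key step. This is shorter than a phosphonate olefination followed by saponification. The condensation must run in a buffered basic medium that keeps the acetal.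

4 ⇒ 3 ⇒ 2 ⇒ 1. Removing the acetal gives salicylaldehyde 3. Its methoxy group para to the hydroxyl is cut at the aryl C–O bond to bromide 2, and the C–Br bond of 2 is cut to o-vanillin 1. Compound 1 already has the formyl carbon, the hydroxyl and one methoxy group in the right relationship, and the free position para to the hydroxyl is where bromine enters. The forward steps are a regioselective bromination, a copper-mediated exchange of bromide for methoxide, and O-alkylation of a hindered phenol.

## Roads not taken

Alternative 1: The cut goes through the arene at C1–C6 and opens it to an acyclic polyketone. In the forward direction methyl 3,5,7-trioxooctacosanoate A1 would undergo aldol condensation of its C2 methylene onto the C7 ketone and aromatize to methyl 2-heneicosyl-4,6-dihydroxybenzoate A2.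
- Merits: the ring, the chain and two oxygens are set in one biomimetic step from open-chain material; the alkyl/oxygen regiochemistry is fixed by the chain; no metal or electrolysis is needed.
- Weak points: A2 has a carbon substituent where 14 needs its C1 oxygen. After methylation of both hydroxyls of A2, an ester flanked by the chain and a methoxy group must be degraded to a phenol (reduction to the aldehyde and Dakin or Baeyer–Villiger oxidation, or hydrolysis and Curtius rearrangement), at least four steps on waxy intermediates. A1 needs polyanion acylation chemistry and can also close by Claisen condensation or to a pyranone.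
- Comparison: this road forms the arene more elegantly, but it installs a carbon that must be removed and is no shorter. The chosen plan starts from a ring that already has every oxygen at the right level.

Alternative 2: The cut is the C4–O bond. In the forward direction 2-heneicosyl-6-methoxyphenol A3 would be oxidized at an anode in a methanolic electrolyte with loss of four electrons, forming two C4–O bonds and giving 2-heneicosyl-4,4,6-trimethoxycyclohexa-2,5-dien-1-one A4. A two-electron reduction of A4 with loss of one methoxy group would then give 14.
- Merits: A3 is two steps from o-vanillin 1 (olefination with a C20 ylide, hydrogenation), no protecting group is needed, and the whole route is about four steps.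
- Weak points: A4 is an acid-labile ketal that hydrolyses to 2-heneicosyl-6-methoxy-1,4-benzoquinone A5, and reduction of A5 gives a hydroquinone that has lost the C4 methyl group. Solvent attack at the methoxy-bearing ortho carbon can compete. A3 is poorly soluble in a methanolic electrolyte. The final reduction of A4 must stop exactly at the monoether.
- Comparison: on step count this road is clearly better, by about five steps. The chosen plan sets against it that the ring is never raised to the quinone level, that the oxygen pattern is fixed on a small crystalline aldehyde before the lipid is attached, and that the chain length can be varied by changing the fatty acid.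

Alternative 3: The cut is the ring bond C4–C5, made by ring expansion of a four-membered ring. In the forward direction racemic 3-methoxy-4-(methoxymethoxy)-4-(tricos-1-en-2-yl)cyclobut-2-en-1-one A6 would open on heating to a dienylketene and close by six-electron electrocyclization (Moore rearrangement) to 3-heneicosyl-5-methoxy-4-(methoxymethoxy)phenol A7. O-Methylation of A7 and removal of the acetal would follow.
- Merits: the regiochemistry of A7 is dictated by connectivity, all three oxygens are differentiated by construction, and the thermal step is clean.
- Weak points: A6 needs a squaric acid derived building block that has to be prepared, a 2-metallated long-chain 1-alkene that is not an article of commerce, regioselective carbonyl addition, and protection of a tertiary alcohol.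
- Comparison: the length is roughly that of the chosen plan, and this road would be better for analogues with other ring substituents. The chosen plan has the advantage of commodity starting materials and of precedent for every step on closely related substrates.

Key step: step 8

Remark: bromide 2 can also be bought; its one-step preparation from o-vanillin is included so that the route starts from a commodity chemical.

Step 1
Reactants: 1 o-vanillin (2-hydroxy-3-methoxybenzaldehyde)
Product: 2 5-bromo-2-hydroxy-3-methoxybenzaldehyde
Conditions: Br2, NaOAc, AcOH, rt
Reagents that add atoms: bromine, BrBr
Why: Electrophilic aromatic bromination; the hydroxyl is the strongest director and both its ortho positions are occupied, so bromine should enter para to it (C5), which is also meta to the deactivating formyl group, while NaOAc buffers the HBr.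

Step 2
Reactants: 2 5-bromo-2-hydroxy-3-methoxybenzaldehyde
Product: 3 2-hydroxy-3,5-dimethoxybenzaldehyde
Conditions: NaOCH3 (excess), CuBr (cat.), EtOAc (cat.), CH3OH–DMF, reflux; then aq. HCl
Reagents that add atoms: sodium methoxide, [Na+].[O-]C
Why: Copper-catalysed Ullmann-type methoxylation of an aryl bromide, the reaction type that converts 5-bromovanillin into syringaldehyde; monovalent copper (CuBr) mediates the exchange, the formyl group and the phenoxide are tolerated, and acidic work-up returns the free phenol.

Step 3
Reactants: 3 2-hydroxy-3,5-dimethoxybenzaldehyde
Product: 4 3,5-dimethoxy-2-(methoxymethoxy)benzaldehyde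
Conditions: MOMCl, iPr2NEt, CH2Cl2, 0 °C to rt
Reagents that add atoms: chloromethyl methyl ether, COCCl
Why: O-Alkylation of the phenol with an alpha-chloro ether and a hindered amine base; the resulting acetal withstands base, H2 over Pd/C and cathodic reduction, blocks coumarin formation in step 4 and lactonization in step 6, and is removable with dilute acid.

Step 4
Reactants: 4 3,5-dimethoxy-2-(methoxymethoxy)benzaldehyde; 5 malonic acid
Product: 7 (E)-3-[3,5-dimethoxy-2-(methoxymethoxy)phenyl]prop-2-enoic acid, via arylidenemalonic acid 6 (not isolated)
Conditions: pyridine, piperidine (cat.), 85 °C; cold dilute citric acid work-up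
Reagents that add atoms: none
Why: Knoevenagel condensation in the Doebner modification; piperidine activates the aldehyde as its iminium ion, malonate adds, and diacid 6 loses CO2 in hot pyridine to give the thermodynamically preferred E acid, while the pyridine-buffered medium should leave the acetal intact (the alkene geometry is erased in step 5).

Step 5
Reactants: 7 (E)-3-[3,5-dimethoxy-2-(methoxymethoxy)phenyl]prop-2-enoic acid
Product: 8 3-[3,5-dimethoxy-2-(methoxymethoxy)phenyl]propanoic acid
Conditions: H2 (1 atm), 10% Pd/C, EtOAc, rt
Reagents that add atoms: none
Why: Heterogeneous catalytic hydrogenation of a conjugated C=C bond; the aryl methyl ethers and the methoxymethyl acetal have no benzylic C–O bond and should not be hydrogenolysed under neutral conditions.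

Step 6
Reactants: 8 3-[3,5-dimethoxy-2-(methoxymethoxy)phenyl]propanoic acid; 9 N-hydroxyphthalimide
Product: 10 1,3-dioxoisoindolin-2-yl 3-[3,5-dimethoxy-2-(methoxymethoxy)phenyl]propanoate
Conditions: DIC, DMAP (cat.), CH2Cl2, rt
Reagents that add atoms: none
Why: Carbodiimide (Steglich-type) esterification; N,N'-diisopropylcarbodiimide activates the acid, DMAP transfers the acyl group to the N-hydroxy imide, and the masked ortho oxygen cannot compete by lactonization.

Step 7
Reactants: 11 eicosanoic acid; 9 N-hydroxyphthalimide
Product: 12 1,3-dioxoisoindolin-2-yl eicosanoate
Conditions: DIC, DMAP (cat.), CH2Cl2, rt
Reagents that add atoms: none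
Why: The same carbodiimide esterification applied to a saturated fatty acid; the redox-active ester should be a stable solid that can be purified by recrystallization.

Step 8
Reactants: 10 1,3-dioxoisoindolin-2-yl 3-[3,5-dimethoxy-2-(methoxymethoxy)phenyl]propanoate; 12 1,3-dioxoisoindolin-2-yl eicosanoate (3 equiv)
Product: 13 1-heneicosyl-3,5-dimethoxy-2-(methoxymethoxy)benzene
Conditions: NiCl2·6H2O (20 mol%), 2,2'-bipyridine (20 mol%), AgNO3 (0.3 equiv), DMF (THF cosolvent if needed), Mg anode/reticulated vitreous carbon cathode, undivided cell, constant current, rt
Reagents that add atoms: none
Why: This is the nickel-electrocatalytic doubly decarboxylative coupling of two N-hydroxyphthalimide esters of primary acids, a known reaction type applied here to a new pair of esters. The divalent nickel–bipyridine complex is reduced at the cathode to low-valent nickel, which passes single electrons to 10 and 12; each ester radical anion breaks its N–O bond and loses CO2 to leave phthalimide anion and a primary alkyl radical, while the dissolving magnesium anode supplies the counter-ions. Nickel captures one radical and then the other, and the dialkylnickel species, most plausibly of trivalent nickel, forms C2'–C3' by reductive elimination; AgNO3 is reduced to silver on the cathode, a surface on which the nickel-mediated path is expected to outrun direct reduction of the esters to alkanes. No ring closes and no stereocentre is formed. The selectivity needed is cross-coupling over the two homodimers; both radicals are unhindered primary ones, so the substrates give no bias and the pairing is close to statistical, which is why the cheap ester 12 is used in threefold excess so that most radicals from 10 meet a C19 partner. The expected by-products are the C38 alkane, far less polar than 13, and a little diarylbutane, more polar than 13, so chromatography on silica should separate them. Chemoselectivity comes from the reducing medium: the trioxygenated ring, the methyl ethers and the acetal are inert at the cathode, whereas an anodic Kolbe coupling would oxidize the ring before the carboxylates. The methoxymethyl group also removes the phenoxide and lactone chemistry that a free ortho hydroxyl would bring.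

Step 9
Reactants: 13 1-heneicosyl-3,5-dimethoxy-2-(methoxymethoxy)benzene
Product: 14 6-heneicosyl-2,4-dimethoxyphenol
Conditions: aq. HCl (3 M), CH3OH–THF, 45 °C, under argon
Reagents that add atoms: none
Why: Acid-catalysed acetal cleavage through the oxocarbenium ion, with methanol taking up the formaldehyde unit; aryl methyl ethers and the alkyl chain are inert to dilute HCl, THF keeps the waxy substrate in solution, and argon protects the oxidation-prone para-methoxyphenol.

Compound list

1 | o-vanillin (2-hydroxy-3-methoxybenzaldehyde) | COc1cccc(C=O)c1O | starting material
2 | 5-bromo-2-hydroxy-3-methoxybenzaldehyde | COc1cc(Br)cc(C=O)c1O | intermediate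
3 | 2-hydroxy-3,5-dimethoxybenzaldehyde | COc1cc(OC)cc(C=O)c1O | intermediate
4 | 3,5-dimethoxy-2-(methoxymethoxy)benzaldehyde | COCOc1c(C=O)cc(OC)cc1OC | intermediate
5 | malonic acid | OC(=O)CC(=O)O | starting material
6 | 2-{[3,5-dimethoxy-2-(methoxymethoxy)phenyl]methylidene}propanedioic acid (not isolated) | COCOc1c(C=C(C(=O)O)C(=O)O)cc(OC)cc1OC | intermediate
7 | (E)-3-[3,5-dimethoxy-2-(methoxymethoxy)phenyl]prop-2-enoic acid | COCOc1c(/C=C/C(=O)O)cc(OC)cc1OC | intermediate
8 | 3-[3,5-dimethoxy-2-(methoxymethoxy)phenyl]propanoic acid | COCOc1c(CCC(=O)O)cc(OC)cc1OC | intermediate
9 | N-hydroxyphthalimide | O=C1c2ccccc2C(=O)N1O | starting material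
10 | 1,3-dioxoisoindolin-2-yl 3-[3,5-dimethoxy-2-(methoxymethoxy)phenyl]propanoate | COCOc1c(CCC(=O)ON2C(=O)c3ccccc3C2=O)cc(OC)cc1OC | intermediate
11 | eicosanoic acid | CCCCCCCCCCCCCCCCCCCC(=O)O | starting material
12 | 1,3-dioxoisoindolin-2-yl eicosanoate | CCCCCCCCCCCCCCCCCCCC(=O)ON1C(=O)c2ccccc2C1=O | intermediate
13 | 1-heneicosyl-3,5-dimethoxy-2-(methoxymethoxy)benzene | CCCCCCCCCCCCCCCCCCCCCc1cc(OC)cc(OC)c1OCOC | intermediate
14 | 6-heneicosyl-2,4-dimethoxyphenol | CCCCCCCCCCCCCCCCCCCCCc1cc(OC)cc(OC)c1O | target

Total step count: 9. Longest linear sequence: 8 steps (steps 1 to 6, 8 and 9); step 7 is a one-step branch.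

Least certain steps

Step 8 (key step). The pairing of two equally reactive primary radicals is statistical, so part of 10 will be lost to its homodimer. Radicals may also be reduced or abstract hydrogen before nickel captures them, and the long-chain ester or the waxy product may come out of solution and foul the cathode. These problems lower throughput more than they threaten feasibility. If the coupling cannot be made preparatively useful, the chain is attached by olefination instead, which gives up the C2'–C3' bond formation and serves only as a supply route. This fallback sets out from aldehyde 4 and comes back to the route at 13. 1-Bromoeicosane F1 is heated with PPh3 in toluene to give eicosyl(triphenyl)phosphonium bromide F2. Deprotonation of F2 with NaN(SiMe3)2 (THF, −78 °C) gives eicosylidene(triphenyl)phosphorane F3 in the flask, and F3 is condensed with 4 in a Wittig reaction (−78 °C to rt) to give (Z)-1-(henicos-1-en-1-yl)-3,5-dimethoxy-2-(methoxymethoxy)benzene F4. The alkene geometry of F4 is of no consequence, because hydrogenation of F4 (H2, Pd/C, EtOAc) gives 13.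

Step 2. Substitution on an electron-rich bromophenoxide may be slow, copper-mediated hydrodebromination may compete and return material that is hard to separate, and the aldehyde may suffer under hot methoxide. The fallback builds the aldehyde onto a ring that already has both methoxy groups. It does not use 1 or 2; it sets out from purchased 2,4-dimethoxyphenol F5 and comes back to the route at 3. Magnesium-mediated ortho-formylation of F5 (MgCl2, Et3N, paraformaldehyde, CH3CN, reflux; Casnati–Skattebøl reaction) should put the formyl group on the only free position ortho to the hydroxyl and give 3.

Step 4. The acetal may be lost in hot pyridine containing malonic acid, after which the freed phenol would close onto the malonate to a coumarin; decarboxylation of 6 may also stall. The fallback avoids the hot acidic medium, sets out from 4 and comes back to the route at 8, at the cost of one step. Horner–Wadsworth–Emmons olefination of 4 with triethyl phosphonoacetate (NaH, THF, 0 °C to rt) gives ethyl (E)-3-[3,5-dimethoxy-2-(methoxymethoxy)phenyl]prop-2-enoate F6. Hydrogenation of F6 (H2, Pd/C, EtOAc) gives ethyl 3-[3,5-dimethoxy-2-(methoxymethoxy)phenyl]propanoate F7, and saponification of F7 (LiOH, THF–H2O, then cold dilute HCl to pH 4) gives 8.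

Further compounds

F1 | step 8 | 1-bromoeicosane | CCCCCCCCCCCCCCCCCCCCBr
F2 | step 8 | eicosyl(triphenyl)phosphonium bromide | CCCCCCCCCCCCCCCCCCCC[P+](c1ccccc1)(c1ccccc1)c1ccccc1.[Br-]
F3 | step 8 | eicosylidene(triphenyl)phosphorane | CCCCCCCCCCCCCCCCCCCC=P(c1ccccc1)(c1ccccc1)c1ccccc1
F4 | step 8 | (Z)-1-(henicos-1-en-1-yl)-3,5-dimethoxy-2-(methoxymethoxy)benzene | CCCCCCCCCCCCCCCCCCC/C=C\c1cc(OC)cc(OC)c1OCOC
F5 | step 2 | 2,4-dimethoxyphenol | COc1ccc(O)c(OC)c1
F6 | step 4 | ethyl (E)-3-[3,5-dimethoxy-2-(methoxymethoxy)phenyl]prop-2-enoate | CCOC(=O)/C=C/c1cc(OC)cc(OC)c1OCOC
F7 | step 4 | ethyl 3-[3,5-dimethoxy-2-(methoxymethoxy)phenyl]propanoate | CCOC(=O)CCc1cc(OC)cc(OC)c1OCOC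
A1 | alternative 1 | methyl 3,5,7-trioxooctacosanoate | CCCCCCCCCCCCCCCCCCCCCC(=O)CC(=O)CC(=O)CC(=O)OC
A2 | alternative 1 | methyl 2-heneicosyl-4,6-dihydroxybenzoate | CCCCCCCCCCCCCCCCCCCCCc1cc(O)cc(O)c1C(=O)OC
A3 | alternative 2 | 2-heneicosyl-6-methoxyphenol | CCCCCCCCCCCCCCCCCCCCCc1cccc(OC)c1O
A4 | alternative 2 | 2-heneicosyl-4,4,6-trimethoxycyclohexa-2,5-dien-1-one | CCCCCCCCCCCCCCCCCCCCCC1=CC(OC)(OC)C=C(OC)C1=O
A5 | alternative 2 | 2-heneicosyl-6-methoxy-1,4-benzoquinone | CCCCCCCCCCCCCCCCCCCCCC1=CC(=O)C=C(OC)C1=O
A6 | alternative 3 | racemic 3-methoxy-4-(methoxymethoxy)-4-(tricos-1-en-2-yl)cyclobut-2-en-1-one | COC1=CC(=O)C1(OCOC)C(=C)CCCCCCCCCCCCCCCCCCCCC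
A7 | alternative 3 | 3-heneicosyl-5-methoxy-4-(methoxymethoxy)phenol | CCCCCCCCCCCCCCCCCCCCCc1cc(O)cc(OC)c1OCOC
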